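## Retrosynthetic overview
1. The acrylic acid comes from an isopropenyl group by two late C–O forming oxidations. The C9 ester comes from the 9β-alcohol and (S)-3-methylpentanoic acid (acyl C–O bond).
2. Key bond C4–O: the tertiary carbinol comes from the planar eudesm-4-yl cation and water, which attacks the α face, away from the C10 methyl group.
3. The cation comes from a monocyclic keto acid. Loss of CO2 gives a C2 radical that closes ring A (C2–C3) onto the C5 isopropenyl group.
4. The keto acid comes from (R)-carvone, an isopropenyl nucleophile (C5, anti to C7) and methyl acrylate (C10, anti to C5). The carvone C=O becomes C9–O.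
5. Ring order: ring B is the carvone ring as bought, and ring A is closed in step 3. All ring stereocentres are relayed from C7 of carvone.

Numbering: eudesmane numbering is used (C4 carbinol, C5 ring-fusion CH, C7 side-chain carbon, C9 oxygenated carbon, C10 quaternary carbon). β is the face of the C10 methyl group and α is the opposite face.

Assumption: (S)-3-methylpentanoic acid is bought as the single enantiomer.

## Route

Step 1
Reactants: 1 (R)-(−)-carvone; 2 isopropenylmagnesium bromide
Product: 4 (3R,5R)-2-methyl-3,5-di(prop-1-en-2-yl)cyclohexan-1-one (C2 epimer mixture), via bromomagnesium enolate 3 (not isolated)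
Conditions: CuBr·SMe2 (10 mol %), THF, −40 to 0 °C; aq NH4Cl
Reagents that add atoms: none
Why: Copper-catalysed conjugate addition of a Grignard reagent, in which the nucleophile enters axially on the face opposite to the C7 isopropenyl group and so sets C5 trans to C7, while the enolisable C10 centre is left as an inconsequential epimer mixture.

Step 2
Reactants: 4 (3R,5R)-2-methyl-3,5-di(prop-1-en-2-yl)cyclohexan-1-one; 5 methyl acrylate
Product: 8 3-[(1S,4R,6S)-1-methyl-2-oxo-4,6-di(prop-1-en-2-yl)cyclohexyl]propanoic acid, via N-benzyl imine 6 (not isolated), via imino ester 7 (not isolated)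
Conditions: BnNH2, 4 Å MS, toluene, 80 °C; 5 (3 equiv, neat), 60 °C; LiOH, THF/MeOH/H2O, rt; aq HCl to pH 3, rt
Reagents that add atoms: lithium hydroxide [Li+].[OH-]; water O; benzylamine NCc1ccccc1 (atoms only in 6 and 7)
Why: Imine–secondary enamine Michael addition (d'Angelo type, aza-ene-like transition state) reacts only through the more substituted enamine at C10 and meets the acrylate on the face opposite to the pseudo-axial C5 isopropenyl group, which sets quaternary C10 (S, chain trans and methyl cis to the C5 group), and saponification with imine hydrolysis then frees the keto acid.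

Step 3
Reactants: 8 3-[(1S,4R,6S)-1-methyl-2-oxo-4,6-di(prop-1-en-2-yl)cyclohexyl]propanoic acid
Product: 10 (3R,4aR,5R,8aS)-5-hydroxy-5,8a-dimethyl-3-(prop-1-en-2-yl)octahydronaphthalen-1(2H)-one (4α-hydroxy-7α-isopropenyl-eudesm-11-en-9-one), via redox-active ester 9 (not isolated)
Conditions: N-hydroxyphthalimide, N,N'-diisopropylcarbodiimide, DMAP (5 mol %), CH2Cl2, rt; filter, swap solvent; Ir(ppy)3 (1 mol %), degassed acetone/H2O 9:1 (0.005 mol/L), 450 nm LED, rt
Reagents that add atoms: water O; N-hydroxyphthalimide ON1C(=O)c2ccccc2C1=O (atoms only in 9)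
Why: Proposed new method: a redox-neutral decarboxylative 6-endo radical cyclisation ended by radical–polar crossover hydroxylation, in which excited Ir(ppy)3 gives one electron to ester 9, which loses phthalimide anion and CO2 to leave the primary C2 radical; this radical, held beside the C5 isopropenyl group by the trans-diequatorial arrangement on ring B, adds to the CH2 terminus (6-endo mode, preferred for hex-5-enyl radicals substituted at C5, since the 5-exo mode would need a trans-hydrindane with a new quaternary carbon) and closes ring A; the tertiary C4 radical is oxidised by the tetravalent iridium complex to the eudesm-4-yl cation, and water forms the C4–O bond from the α face because the β face is screened by the syn-axial C10 methyl group, which sets C4 (R, equatorial OH, axial CH3), while the remote C7 isopropenyl group cannot reach the radical; the closest known reaction types are photoredox decarboxylative C–O bond formation from tertiary N-hydroxyphthalimide esters by radical–polar crossover and decarboxylative oxyalkylation of styrenes, neither of which has been shown for a cyclisation onto an unactivated 1,1-dialkyl alkene ended by water.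

Step 4
Reactants: 10 (3R,4aR,5R,8aS)-5-hydroxy-5,8a-dimethyl-3-(prop-1-en-2-yl)octahydronaphthalen-1(2H)-one
Product: 11 (1S,3R,4aR,5R,8aS)-5,8a-dimethyl-3-(prop-1-en-2-yl)decahydronaphthalene-1,5-diol (9β-alcohol)
Conditions: SmI2 (2.5 equiv), H2O, Et3N, THF, rt
Reagents that add atoms: none
Why: Single-electron ketone reduction by divalent samarium (dissolving-metal type, through ketyl and carbanion) gives the thermodynamically preferred equatorial 9β-alcohol (S) and avoids hydride delivery, which is hindered on both faces (axial C7 isopropenyl on α, C10 methyl on β), while the isolated alkene and the tertiary alcohol are inert.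

Step 5
Reactants: 11 (1S,3R,4aR,5R,8aS)-5,8a-dimethyl-3-(prop-1-en-2-yl)decahydronaphthalene-1,5-diol; 12 (S)-3-methylpentanoic acid
Product: 14 (1S,3R,4aR,5R,8aS)-5-hydroxy-5,8a-dimethyl-3-(prop-1-en-2-yl)decahydronaphthalen-1-yl (3S)-3-methylpentanoate, via mixed anhydride 13 (not isolated)
Conditions: 12, 2,4,6-Cl3C6H2COCl, Et3N, THF, rt; then 11, DMAP, toluene, 40 °C
Reagents that add atoms: 2,4,6-trichlorobenzoyl chloride O=C(Cl)c1c(Cl)cc(Cl)cc1Cl (atoms only in 13)
Why: Yamaguchi esterification forms the acyl C–O bond at the only acylable hydroxyl group (secondary C9-OH, the tertiary C4-OH being inert) and touches neither C9 nor the side-chain stereocentre.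

Step 6
Reactants: 14 (1S,3R,4aR,5R,8aS)-5-hydroxy-5,8a-dimethyl-3-(prop-1-en-2-yl)decahydronaphthalen-1-yl (3S)-3-methylpentanoate
Product: 15 (1S,3R,4aR,5R,8aS)-5-hydroxy-5,8a-dimethyl-3-(3-oxoprop-1-en-2-yl)decahydronaphthalen-1-yl (3S)-3-methylpentanoate
Conditions: SeO2 (1.2 equiv), 1,4-dioxane, 70 °C
Reagents that add atoms: selenium dioxide O=[Se]=O
Why: Riley allylic oxidation (ene reaction followed by a [2,3]-sigmatropic shift) acts on the methyl group of the only alkene left in the molecule and carries it to the 2-substituted acrolein without touching C7.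

Step 7
Reactants: 15 (1S,3R,4aR,5R,8aS)-5-hydroxy-5,8a-dimethyl-3-(3-oxoprop-1-en-2-yl)decahydronaphthalen-1-yl (3S)-3-methylpentanoate
Product: 16 2-[(2R,4S,4aS,8R,8aR)-8-hydroxy-4a,8-dimethyl-4-{[(3S)-3-methylpentanoyl]oxy}decahydronaphthalen-2-yl]prop-2-enoic acid (target)
Conditions: NaClO2, NaH2PO4, 2-methyl-2-butene, t-BuOH/H2O, 0 °C to rt
Reagents that add atoms: sodium chlorite [Na+].[O-][Cl+][O-]
Why: Pinnick oxidation converts the enal to the acrylic acid under buffered, weakly acidic conditions that neither move the double bond into conjugation with C7 nor disturb the ester or the tertiary alcohol.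

## Compound list
1 | (R)-(−)-carvone | C=C(C)[C@H]1CC(=O)C(C)=CC1 | starting material
2 | isopropenylmagnesium bromide | C=C(C)[Mg]Br | starting material
3 | bromomagnesium enolate of 4 (C9–O–MgBr, C9=C10) | C=C(C)[C@H]1CC(O[Mg]Br)=C(C)[C@H](C(C)=C)C1 | intermediate
4 | (3R,5R)-2-methyl-3,5-di(prop-1-en-2-yl)cyclohexan-1-one, the two isopropenyl groups trans, C2 epimer mixture | C=C(C)[C@H]1CC(=O)C(C)[C@H](C(C)=C)C1 | intermediate
5 | methyl acrylate | C=CC(=O)OC | starting material
6 | N-benzyl imine of 4 | C=C(C)[C@H]1CC(=NCc2ccccc2)C(C)[C@H](C(C)=C)C1 | intermediate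
7 | methyl 3-[(1S,4R,6S)-2-(benzylimino)-1-methyl-4,6-di(prop-1-en-2-yl)cyclohexyl]propanoate | C=C(C)[C@H]1CC(=NCc2ccccc2)[C@@](C)(CCC(=O)OC)[C@H](C(C)=C)C1 | intermediate
8 | 3-[(1S,4R,6S)-1-methyl-2-oxo-4,6-di(prop-1-en-2-yl)cyclohexyl]propanoic acid | C=C(C)[C@H]1CC(=O)[C@@](C)(CCC(=O)O)[C@H](C(C)=C)C1 | intermediate
9 | 1,3-dioxoisoindolin-2-yl ester of 8 | C=C(C)[C@H]1CC(=O)[C@@](C)(CCC(=O)ON2C(=O)c3ccccc3C2=O)[C@H](C(C)=C)C1 | intermediate
10 | (3R,4aR,5R,8aS)-5-hydroxy-5,8a-dimethyl-3-(prop-1-en-2-yl)octahydronaphthalen-1(2H)-one, trans-decalin, 4α-OH, 7α-isopropenyl | C=C(C)[C@H]1CC(=O)[C@@]2(C)CCC[C@@](C)(O)[C@@H]2C1 | intermediate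
11 | (1S,3R,4aR,5R,8aS)-5,8a-dimethyl-3-(prop-1-en-2-yl)decahydronaphthalene-1,5-diol | C=C(C)[C@H]1C[C@H](O)[C@@]2(C)CCC[C@@](C)(O)[C@@H]2C1 | intermediate
12 | (S)-3-methylpentanoic acid | OC(=O)C[C@@H](C)CC | starting material
13 | (3S)-3-methylpentanoic 2,4,6-trichlorobenzoic anhydride | O=C(C[C@@H](C)CC)OC(=O)c1c(Cl)cc(Cl)cc1Cl | intermediate
14 | (1S,3R,4aR,5R,8aS)-5-hydroxy-5,8a-dimethyl-3-(prop-1-en-2-yl)decahydronaphthalen-1-yl (3S)-3-methylpentanoate | C=C(C)[C@H]1C[C@H](OC(=O)C[C@@H](C)CC)[C@@]2(C)CCC[C@@](C)(O)[C@@H]2C1 | intermediate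
15 | (1S,3R,4aR,5R,8aS)-5-hydroxy-5,8a-dimethyl-3-(3-oxoprop-1-en-2-yl)decahydronaphthalen-1-yl (3S)-3-methylpentanoate | C=C(C=O)[C@H]1C[C@H](OC(=O)C[C@@H](C)CC)[C@@]2(C)CCC[C@@](C)(O)[C@@H]2C1 | intermediate
16 | 2-[(2R,4S,4aS,8R,8aR)-8-hydroxy-4a,8-dimethyl-4-{[(3S)-3-methylpentanoyl]oxy}decahydronaphthalen-2-yl]prop-2-enoic acid | C=C(C(=O)O)[C@H]1C[C@H](OC(=O)C[C@@H](C)CC)[C@@]2(C)CCC[C@@](C)(O)[C@@H]2C1 | target

## Step count and risks
Total step count: 7. Longest linear sequence: 7 (1 to 16).

Step 2 (quaternary C10 next to the branched C5). The hindered enamine may add slowly, or the adduct may close to a bicyclic lactam.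
- The fallback sets out from enolate 3 and comes back at 8.
- Enolate 3 is not quenched. It is alkylated in the same flask with allyl bromide (DMPU, −20 °C to rt), again anti to the C5 group, to give the allyl ketone F1.
- Disiamylborane adds only to the monosubstituted alkene and gives the trialkylborane F2.
- NaBO3 oxidation gives the primary alcohol F3.
- TEMPO/PhI(OAc)2 in wet MeCN takes F3 through the aldehyde F4 to acid 8.

Step 3 (proposed new step). The radical may close 5-exo or shift a hydrogen atom from C8. The cation may lose a proton or take up water on the β face.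
- The fallback uses known chemistry only. It sets out from enolate 3 and comes back at 11.
- Enolate 3 is alkylated in the flask of step 1 with but-3-en-1-yl trifluoromethanesulfonate (DMPU) to give the butenyl ketone F5.
- Ring-closing metathesis with the second-generation Grubbs catalyst joins the butenyl group to the neighbouring C5 isopropenyl group and gives the trans-fused dienone F6.
- SmI2/H2O/Et3N gives the equatorial dienol F7.
- mCPBA (1 equiv, 0 °C) epoxidises the trisubstituted ring alkene in preference to the isopropenyl group and from the α face, giving the epoxy alcohol F8.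
- LiEt3BH opens the epoxide at the less substituted C3 to give diol 11.

Step 4 (configuration at C9). Protonation of the hindered ketyl or carbanion may give part of the axial alcohol.
- The fallback sets out from 10 and comes back at 11.
- LiAlH4 reduces 10 mainly to the axial 9α-alcohol F9.
- The epimers are then equilibrated under Meerwein–Ponndorf–Verley/Oppenauer conditions (Al(Oi-Pr)3, trace acetone, i-PrOH/toluene, reflux) through ketone 10.
- The equilibrium favours the equatorial alcohol 11, which lacks the syn-axial contact with the C7 isopropenyl group.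

## Further compounds
F1 | step 2 | (2S,3S,5R)-2-allyl-2-methyl-3,5-di(prop-1-en-2-yl)cyclohexan-1-one | C=C(C)[C@H]1CC(=O)[C@@](C)(CC=C)[C@H](C(C)=C)C1
F2 | step 2 | terminal bis(3-methylbutan-2-yl)borane adduct of F1 | C=C(C)[C@H]1CC(=O)[C@@](C)(CCCB(C(C)C(C)C)C(C)C(C)C)[C@H](C(C)=C)C1
F3 | step 2 | (2S,3S,5R)-2-(3-hydroxypropyl)-2-methyl-3,5-di(prop-1-en-2-yl)cyclohexan-1-one | C=C(C)[C@H]1CC(=O)[C@@](C)(CCCO)[C@H](C(C)=C)C1
F4 | step 2 | 3-[(1S,4R,6S)-1-methyl-2-oxo-4,6-di(prop-1-en-2-yl)cyclohexyl]propanal | C=C(C)[C@H]1CC(=O)[C@@](C)(CCC=O)[C@H](C(C)=C)C1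
F5 | step 3 | (2S,3S,5R)-2-(but-3-en-1-yl)-2-methyl-3,5-di(prop-1-en-2-yl)cyclohexan-1-one | C=C(C)[C@H]1CC(=O)[C@@](C)(CCC=C)[C@H](C(C)=C)C1
F6 | step 3 | eudesma-3,11-dien-9-one with 5α-H, 7α-isopropenyl and 10β-methyl | C=C(C)[C@H]1CC(=O)[C@@]2(C)CCC=C(C)[C@@H]2C1
F7 | step 3 | 9β-alcohol of F6 | C=C(C)[C@H]1C[C@H](O)[C@@]2(C)CCC=C(C)[C@@H]2C1
F8 | step 3 | 3α,4α-epoxide of F7 | C=C(C)[C@H]1C[C@H](O)[C@@]2(C)CC[C@H]3O[C@@]3(C)[C@@H]2C1
F9 | step 4 | 9α-epimer (axial alcohol) of 11 | C=C(C)[C@H]1C[C@@H](O)[C@@]2(C)CCC[C@@](C)(O)[C@@H]2C1
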